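**Plan**

1. Ring numbering: C1 carries CO2H, C2 and C4 the oxygens, C6 the side chain C1′–C13′. The retrosynthesis first removes the two acetates and three benzyl groups, then cuts C6–C1′ and C1–CO2H in one operation (carbanion + 3,5-bis(benzyloxy)benzyne + CO2), then C3′–C4′ and C10′–C11′ of the chain.
2. Enabling feature: C1 sits between C2–O and C6–CH2, so the single benzene ring carries a contiguous O / CO2H / CH2 pattern. This is what a nucleophile followed by an electrophile leave on a 3-alkoxyaryne, and no ring has to be built.
3. Forward: hept-6-enyl Grignard opens (S)-propylene oxide (C10′–C11′); the alkene end becomes a primary bromide whose Grignard opens (S)-epichlorohydrin (C3′–C4′). The resulting chlorohydrin diol is lithiated at C1′, added to the aryne and trapped with CO2; benzyl ester, diacetate and hydrogenolysis follow.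
4. Stereochemistry: C12′ (S) comes from (S)-propylene oxide and C2′ (S) from (S)-epichlorohydrin. Both epoxides are opened at CH2, and no later step breaks a bond at either centre.
5. The aryne is released from a vicinal dibromide by Br/Li exchange between −100 and −78 °C. It therefore forms while the β-oxido carbanion is still intact, and no alkyllithium base has to deprotonate a ring that carries benzyl ethers.
6. Remark: the key-step product is handled as its lithium carboxylate and esterified without acidification, because the free 2′-hydroxy acid is expected to close to the six-membered lactone.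

Key step: step 9

**Route**

Step 1
Reactants: 1 5-bromobenzene-1,3-diol
Product: 2 1,3-bis(benzyloxy)-5-bromobenzene
Conditions: BnBr (2.2 equiv), K2CO3 (2.5 equiv), DMF, 60 °C
Reagents that add atoms: benzyl bromide, BrCc1ccccc1
Why: Williamson ether synthesis on both phenoxides; benzyl is chosen because all benzyl groups of the route can be removed together by hydrogenolysis at the end.

Step 2
Reactants: 2 1,3-bis(benzyloxy)-5-bromobenzene
Product: 3 1,5-bis(benzyloxy)-2,3-dibromobenzene
Conditions: NBS (1.0 equiv), MeCN, 0 °C → rt, dark
Reagents that add atoms: N-bromosuccinimide, O=C1CCC(=O)N1Br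
Why: Electrophilic aromatic bromination, expected para to one benzyloxy group and ortho to the other (the carbon beside the ring bromine) because the position between the two benzyloxy groups is the more crowded one, as is usual for 5-substituted resorcinol diethers.

Step 3
Reactants: 4 7-bromohept-1-ene; 5 (S)-propylene oxide
Product: 7 (2S)-dec-9-en-2-ol, via hept-6-en-1-ylmagnesium bromide 6 (not isolated)
Conditions: Mg (I2 cat.), THF, rt; then CuI (10 mol%), 5 (1.3 equiv), THF, −30 → 0 °C; then H2O (aq NH4Cl wash)
Reagents that add atoms: none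
Why: Copper-catalysed SN2 opening of a terminal epoxide by a primary Grignard reagent at the CH2 carbon; the stereocentre of (S)-propylene oxide is not involved and becomes C12′ (S).

Step 4
Reactants: 7 (2S)-dec-9-en-2-ol
Product: 8 tert-butyl{[(2S)-dec-9-en-2-yl]oxy}dimethylsilane
Conditions: TBSCl, imidazole, DMF, rt
Reagents that add atoms: tert-butyldimethylsilyl chloride, CC(C)(C)[Si](C)(C)Cl
Why: Standard silylation of a secondary alcohol, needed so that a Grignard reagent can later be formed at the other chain end.

Step 5
Reactants: 8 tert-butyl{[(2S)-dec-9-en-2-yl]oxy}dimethylsilane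
Product: 10 (9S)-9-[(tert-butyldimethylsilyl)oxy]decan-1-ol, via B-alkyl-9-borabicyclo[3.3.1]nonane 9 (not isolated)
Conditions: 9-BBN, THF, 0 °C → rt; then 3 M NaOH, 30% H2O2, 0 °C → rt
Reagents that add atoms: hydrogen peroxide, OO
Why: Hydroboration–oxidation of the terminal alkene with anti-Markovnikov selectivity should give the primary alcohol; the silyl ether and the stereocentre are inert.

Step 6
Reactants: 10 (9S)-9-[(tert-butyldimethylsilyl)oxy]decan-1-ol
Product: 11 {[(2S)-10-bromodecan-2-yl]oxy}(tert-butyl)dimethylsilane
Conditions: CBr4, PPh3, CH2Cl2, 0 °C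
Reagents that add atoms: carbon tetrabromide, BrC(Br)(Br)Br
Why: The Appel reaction converts the primary alcohol into the bromide under neutral conditions that leave the secondary silyl ether alone.

Step 7
Reactants: 11 {[(2S)-10-bromodecan-2-yl]oxy}(tert-butyl)dimethylsilane; 12 (S)-epichlorohydrin
Product: 14 (2S,12S)-12-[(tert-butyldimethylsilyl)oxy]-1-chlorotridecan-2-ol, via silyloxydecylmagnesium bromide 13 (not isolated)
Conditions: Mg (I2 cat.), THF, 40 °C; then added to 12 (1.2 equiv), CuI (10 mol%), THF, −40 → −20 °C; then H2O (aq NH4Cl wash)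
Reagents that add atoms: none
Why: Copper-catalysed Grignard opening of (S)-epichlorohydrin at the epoxide CH2 at low temperature, where the magnesium chlorohydrinate does not re-close; the epoxide stereocentre is untouched and becomes C2′ (S), and the CH2Cl arm is kept as the future carbanion site.

Step 8
Reactants: 14 (2S,12S)-12-[(tert-butyldimethylsilyl)oxy]-1-chlorotridecan-2-ol
Product: 15 (2S,12S)-1-chlorotridecane-2,12-diol
Conditions: p-TsOH·H2O (10 mol%), MeOH, rt
Reagents that add atoms: none
Why: Acid-catalysed methanolysis of the silyl ether; acid is used instead of fluoride so that the chlorohydrin does not close to the epoxide.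

Step 9
Reactants: 3 1,5-bis(benzyloxy)-2,3-dibromobenzene; 15 (2S,12S)-1-chlorotridecane-2,12-diol; 16 carbon dioxide
Product: 21 lithium 2,4-bis(benzyloxy)-6-[(2S,12S)-2,12-dihydroxytridecyl]benzoate, via C-lithiated dilithium dialkoxide 17 (not isolated), via ortho-bromoaryllithium 18 (not isolated), via 3,5-bis(benzyloxy)benzyne 19 (not isolated), via trilithiated aryl adduct 20 (not isolated)
Conditions: 15, n-BuLi (2.0 equiv), THF, −78 °C, then LiC10H8 (lithium naphthalenide, 2.0 equiv), −78 °C; separately 3 (0.8 equiv), n-BuLi (0.8 equiv), THF, −100 °C; carbanion solution transferred onto the aryllithium at −100 °C, then −78 °C, 1 h; CO2 (gas, excess), −78 → 0 °C; H2O, no acidification; crude salt used directly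
Reagents that add atoms: carbon dioxide 16, O=C=O (also listed as reactant); n-butyllithium, [Li]CCCC (lithium counter-ion)
Why: Proposed new method: deprotonation of both hydroxyls of 15 and reductive lithiation of the C–Cl bond give the β-oxido primary alkyllithium 17, Br/Li exchange on 3 at −100 °C gives 18, which loses LiBr as the bath rises to −78 °C, and 17 then adds to aryne 19 to give aryllithium 20, which CO2 converts into the carboxylate. The closest known reaction type is the addition of simple alkyllithiums to 3-alkoxyarynes with electrophilic trapping of the resulting ortho-alkoxy aryllithium (aryne carbolithiation–carboxylation); β-lithioalkoxides made from chlorohydrins are established carbanions toward carbonyl electrophiles but have not been added to arynes. No ring is closed and no stereocentre is created: C2′ and C12′ travel as lithium alkoxides and none of their bonds is broken. Regioselectivity is needed and should come from the benzyloxy group flanking the triple bond, whose inductive pull places the carbanion on the remote aryne carbon (future C6) and the lithium next to oxygen (future C1), where CO2 enters. Chemoselectivity for addition over loss of Li2O from 17 is also needed; it is sought by letting the aryne form from the ortho-bromoaryllithium at or below −78 °C, where 17 should persist, and by using exactly one equivalent of n-BuLi for the exchange so that no butyllithium competes for the aryne.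

Step 10
Reactants: 21 lithium 2,4-bis(benzyloxy)-6-[(2S,12S)-2,12-dihydroxytridecyl]benzoate
Product: 22 benzyl 2,4-bis(benzyloxy)-6-[(2S,12S)-2,12-dihydroxytridecyl]benzoate
Conditions: BnBr (1.5 equiv), NaHCO3, DMF, rt
Reagents that add atoms: benzyl bromide, BrCc1ccccc1
Why: SN2 O-alkylation of the carboxylate (carboxylate esterification); the neutral alcohols do not compete without strong base, and because the acid is never set free the 2′-hydroxyl has little opportunity to lactonise.

Step 11
Reactants: 22 benzyl 2,4-bis(benzyloxy)-6-[(2S,12S)-2,12-dihydroxytridecyl]benzoate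
Product: 23 benzyl 2,4-bis(benzyloxy)-6-[(2S,12S)-2,12-diacetoxytridecyl]benzoate
Conditions: Ac2O, pyridine, DMAP (cat.), CH2Cl2, 0 °C → rt
Reagents that add atoms: acetic anhydride, CC(=O)OC(C)=O
Why: DMAP-catalysed acylation of both secondary alcohols; only O–H bonds react, so C2′ and C12′ keep their configuration, and the 2′-acetate removes the lactonisation pathway for good.

Step 12
Reactants: 23 benzyl 2,4-bis(benzyloxy)-6-[(2S,12S)-2,12-diacetoxytridecyl]benzoate
Product: 24 6-[(2S,12S)-2,12-diacetoxytridecyl]-2,4-dihydroxybenzoic acid
Conditions: H2 (1 atm), 10% Pd/C, EtOAc, rt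
Reagents that add atoms: none
Why: Catalytic hydrogenolysis of the benzyl ester and both aryl benzyl ethers under neutral conditions; the homobenzylic and alkyl acetates are not hydrogenolysed and no acid or base is present to move acetyl groups.

**Compound list**

1 | 5-bromobenzene-1,3-diol (5-bromoresorcinol) | Oc1cc(O)cc(Br)c1 | starting material
2 | 1,3-bis(benzyloxy)-5-bromobenzene | Brc1cc(OCc2ccccc2)cc(OCc2ccccc2)c1 | intermediate
3 | 1,5-bis(benzyloxy)-2,3-dibromobenzene | Brc1cc(OCc2ccccc2)cc(OCc2ccccc2)c1Br | intermediate
4 | 7-bromohept-1-ene | C=CCCCCCBr | starting material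
5 | (S)-propylene oxide, (2S)-2-methyloxirane | C[C@H]1CO1 | starting material
6 | hept-6-en-1-ylmagnesium bromide | C=CCCCCC[Mg]Br | intermediate
7 | (2S)-dec-9-en-2-ol | C=CCCCCCC[C@H](C)O | intermediate
8 | tert-butyl{[(2S)-dec-9-en-2-yl]oxy}dimethylsilane | C=CCCCCCC[C@H](C)O[Si](C)(C)C(C)(C)C | intermediate
9 | 9-{(9S)-9-[(tert-butyldimethylsilyl)oxy]decyl}-9-borabicyclo[3.3.1]nonane | B1(CCCCCCCC[C@H](C)O[Si](C)(C)C(C)(C)C)C2CCCC1CCC2 | intermediate
10 | (9S)-9-[(tert-butyldimethylsilyl)oxy]decan-1-ol | OCCCCCCCC[C@H](C)O[Si](C)(C)C(C)(C)C | intermediate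
11 | {[(2S)-10-bromodecan-2-yl]oxy}(tert-butyl)dimethylsilane | BrCCCCCCCC[C@H](C)O[Si](C)(C)C(C)(C)C | intermediate
12 | (S)-epichlorohydrin, (2S)-2-(chloromethyl)oxirane | ClC[C@@H]1CO1 | starting material
13 | {(9S)-9-[(tert-butyldimethylsilyl)oxy]decyl}magnesium bromide | Br[Mg]CCCCCCCC[C@H](C)O[Si](C)(C)C(C)(C)C | intermediate
14 | (2S,12S)-12-[(tert-butyldimethylsilyl)oxy]-1-chlorotridecan-2-ol | ClC[C@@H](O)CCCCCCCCC[C@H](C)O[Si](C)(C)C(C)(C)C | intermediate
15 | (2S,12S)-1-chlorotridecane-2,12-diol | ClC[C@@H](O)CCCCCCCCC[C@H](C)O | intermediate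
16 | carbon dioxide | O=C=O | starting material
17 | dilithium (2R,12S)-1-lithiotridecane-2,12-bis(olate); the C1-lithiated dilithium dialkoxide of 15 with unchanged spatial arrangement (the C2 descriptor changes only because CH2Li ranks below the chain) | [Li]C[C@@H](O[Li])CCCCCCCCC[C@H](C)O[Li] | intermediate
18 | [2,4-bis(benzyloxy)-6-bromophenyl]lithium | [Li]c1c(Br)cc(OCc2ccccc2)cc1OCc1ccccc1 | intermediate
19 | 3,5-bis(benzyloxy)benzyne (1,2-didehydro-3,5-bis(benzyloxy)benzene) | C1#CC(OCc2ccccc2)=CC(OCc2ccccc2)=C1 | intermediate
20 | {2,4-bis(benzyloxy)-6-[(2S,12S)-2,12-bis(lithiooxy)tridecyl]phenyl}lithium | [Li]c1c(OCc2ccccc2)cc(OCc2ccccc2)cc1C[C@@H](O[Li])CCCCCCCCC[C@H](C)O[Li] | intermediate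
21 | lithium 2,4-bis(benzyloxy)-6-[(2S,12S)-2,12-dihydroxytridecyl]benzoate | [Li+].[O-]C(=O)c1c(OCc2ccccc2)cc(OCc2ccccc2)cc1C[C@@H](O)CCCCCCCCC[C@H](C)O | intermediate
22 | benzyl 2,4-bis(benzyloxy)-6-[(2S,12S)-2,12-dihydroxytridecyl]benzoate | O=C(OCc1ccccc1)c1c(OCc2ccccc2)cc(OCc2ccccc2)cc1C[C@@H](O)CCCCCCCCC[C@H](C)O | intermediate
23 | benzyl 2,4-bis(benzyloxy)-6-[(2S,12S)-2,12-diacetoxytridecyl]benzoate | O=C(OCc1ccccc1)c1c(OCc2ccccc2)cc(OCc2ccccc2)cc1C[C@@H](OC(C)=O)CCCCCCCCC[C@H](C)OC(C)=O | intermediate
24 | 6-[(2S,12S)-2,12-diacetoxytridecyl]-2,4-dihydroxybenzoic acid (CNP0203944.2) | CC(=O)O[C@@H](CCCCCCCCC[C@H](C)OC(C)=O)Cc1cc(O)cc(O)c1C(=O)O | target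

**Step count and risks**

Total: 12 steps. Longest linear sequence: 10 steps (steps 3–12, from 7-bromohept-1-ene).

Step 9 (riskiest). Three processes could defeat it. The β-oxido carbanion may lose Li2O (β-elimination to the terminal alkene) before it meets the aryne. The aryne may be intercepted by the ortho-bromoaryllithium instead of the carbanion. A benzylic OCH2 proton may be transferred to the aryllithium before CO2 arrives. The fallback uses known chemistry, sets out from 15 and 2, and returns at 21. Chlorohydrin 15 would be closed with K2CO3 in MeOH to (2S)-11-[(2S)-oxiran-2-yl]undecan-2-ol F1; the C2–O bond is not broken, so configuration is kept. Bromide 2 would be converted with Mg in THF into [3,5-bis(benzyloxy)phenyl]magnesium bromide F2. Used in excess with CuI as catalyst, it should open F1 at the CH2 terminus to (2S,12S)-1-[3,5-bis(benzyloxy)phenyl]tridecane-2,12-diol F3, which forms the C6–C1′ bond. NBS in MeCN should then brominate the ring ortho to the side chain and para to a benzyloxy group, giving (2S,12S)-1-[3,5-bis(benzyloxy)-2-bromophenyl]tridecane-2,12-diol F4. Three equivalents of n-BuLi in THF at −78 °C (two for the hydroxyls, one for Br/Li exchange) would generate aryllithium 20 by a conventional exchange, and CO2 would give 21.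

Step 10. The free C2′ hydroxyl may attack the newly formed ester carbonyl during alkylation or on concentration, closing the six-membered lactone with loss of benzyl alcohol. Alkylation of the hindered, di-ortho-substituted carboxylate may also stall. The fallback leaves the carboxyl unprotected, sets out from 21 and returns at 24. Crude 21 would be treated with excess Ac2O, pyridine and DMAP. Acetyl transfer to both hydroxyls is expected to outrun attack on the hindered aroyl end of any mixed anhydride. Aqueous NaHCO3 would cleave the mixed anhydride, and mild acidification should give 2,4-bis(benzyloxy)-6-[(2S,12S)-2,12-diacetoxytridecyl]benzoic acid F5, which can no longer lactonise. Hydrogenolysis (H2, Pd/C, EtOAc) of its two benzyl ethers would give 24.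

Step 2. Bromination may occur at the carbon between the two benzyloxy groups, or a second bromination may follow, giving isomer mixtures that are hard to separate and cannot eliminate to the aryne. The fallback fixes the position through a C–B bond, sets out from 2 and returns at 3. Bromide 2 would be deprotonated ortho to bromine with lithium 2,2,6,6-tetramethylpiperidide in the presence of B(OiPr)3 (THF, −78 °C, in situ trapping). Both positions ortho to bromine are equivalent, and the short-lived 18 should be borylated before it loses LiBr. Hydrolysis should give [2,4-bis(benzyloxy)-6-bromophenyl]boronic acid F6. Ipso-bromodeboronation with CuBr2 in aqueous MeOH would then deliver 3.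

**Further compounds**

F1 | step 9 | (2S)-11-[(2S)-oxiran-2-yl]undecan-2-ol | C1[C@@H](O1)CCCCCCCCC[C@H](C)O
F2 | step 9 | [3,5-bis(benzyloxy)phenyl]magnesium bromide | Br[Mg]c1cc(OCc2ccccc2)cc(OCc2ccccc2)c1
F3 | step 9 | (2S,12S)-1-[3,5-bis(benzyloxy)phenyl]tridecane-2,12-diol | c1c(OCc2ccccc2)cc(OCc2ccccc2)cc1C[C@@H](O)CCCCCCCCC[C@H](C)O
F4 | step 9 | (2S,12S)-1-[3,5-bis(benzyloxy)-2-bromophenyl]tridecane-2,12-diol | Brc1c(OCc2ccccc2)cc(OCc2ccccc2)cc1C[C@@H](O)CCCCCCCCC[C@H](C)O
F5 | step 10 | 2,4-bis(benzyloxy)-6-[(2S,12S)-2,12-diacetoxytridecyl]benzoic acid | OC(=O)c1c(OCc2ccccc2)cc(OCc2ccccc2)cc1C[C@@H](OC(C)=O)CCCCCCCCC[C@H](C)OC(C)=O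
F6 | step 2 | [2,4-bis(benzyloxy)-6-bromophenyl]boronic acid | OB(O)c1c(Br)cc(OCc2ccccc2)cc1OCc1ccccc1
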